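**Plan**
- Retrosynthetic cuts, in order: the C6 ester; the O–C10 bond of the furanone (back to a 1,10-epoxy-3-ketone); C3–C4 of the ten-membered ring (alkenyl iodide + aldehyde); C6–C7 (allylzinc + enal); the butenolide C7=C11 (metathesis) and its ester; C9–C10 (alkenyl Grignard + epichlorohydrin).
- Enabling feature: the furanone oxygen ties C3 to the methyl-bearing C10 across the ring C1–C10, so the ring O–C3–C2–C1–C10 is pre-assembled in a 1,10-epoxy-3-ketone, where the C3 carbonyl oxygen faces the rear of the tertiary epoxide carbon C10.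
- Forward ring order: butenolide (ring-closing metathesis), α-methylene lactone at C7/C8 (Barbier allylation), ten-membered carbocycle (Nozaki–Hiyama–Kishi), five-membered oxygen bridge (epoxy-ketone closure), then oxidation to the furanone and side-chain esterification.
- Stereochemistry: C8 from (S)-epichlorohydrin; C7 and C6 from the chair Barbier addition steered by C8; C1/C10 from a reagent-controlled Shi epoxidation, with C10 inverted in the key step; the side-chain carbinol from ethyl (R)-3-hydroxybutanoate.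
- Alkene geometry: 1(10)E from hydrozirconation–iodination, 4Z from trans-hydroalumination–iodination.

Key step: step 16

Remark: ring atoms carry germacrane numbers (C1–C10 ring, C11–C13 lactone, C14 on C10, C15 on C4); the L-fructose-derived Shi ketone is assumed to be at hand (made from L-sorbose as its mirror image is from D-fructose).

Step 1
Reactants: 1 pent-3-yn-1-ol
Product: 2 1-methoxy-4-[(pent-3-yn-1-yloxy)methyl]benzene
Conditions: NaH, PMBCl, Bu4NI (cat.), DMF, 0 °C to rt
Reagents that add atoms: 4-methoxybenzyl chloride, COc1ccc(CCl)cc1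
Why: Williamson etherification of the primary alkoxide gives a PMB ether that tolerates the organometallic, ylide, ruthenium and zinc steps ahead and can later be removed oxidatively beside an epoxide and a silyl ether.

Step 2
Reactants: 2 1-methoxy-4-[(pent-3-yn-1-yloxy)methyl]benzene
Product: 3 1-{[(3E)-4-iodopent-3-en-1-yl]oxymethyl}-4-methoxybenzene
Conditions: Cp2Zr(H)Cl (2 equiv), THF, 50 °C; then I2, 0 °C
Reagents that add atoms: iodine, II
Why: Hydrozirconation–iodination: syn addition of Zr–H, equilibration by excess reagent to the less hindered methyl-bearing carbon and iodinolysis with retention should give the E iodoalkene that fixes the later C1–C10 geometry.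

Step 3
Reactants: 3 1-{[(3E)-4-iodopent-3-en-1-yl]oxymethyl}-4-methoxybenzene; 4 (S)-epichlorohydrin
Product: 7 (2S,4E)-1-chloro-7-[(4-methoxybenzyl)oxy]-4-methylhept-4-en-2-ol, via vinyllithium 5 (not isolated), via vinylmagnesium bromide 6 (not isolated)
Conditions: t-BuLi (2 equiv), Et2O, −78 °C; MgBr2·OEt2, −78 to −40 °C; CuI (10 mol%), 4, THF, −40 to −10 °C
Reagents that add atoms: none
Why: Iodine–lithium exchange with retention, transmetallation to magnesium and copper-catalysed Grignard opening of the epoxide at its CH2 terminus join C9 to C10, and the C8 carbinol is taken unchanged from (S)-epichlorohydrin.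

Step 4
Reactants: 7 (2S,4E)-1-chloro-7-[(4-methoxybenzyl)oxy]-4-methylhept-4-en-2-ol
Product: 8 (2S)-1-chloro-3-[(2S,3S)-3-{2-[(4-methoxybenzyl)oxy]ethyl}-2-methyloxiran-2-yl]propan-2-ol
Conditions: L-fructose-derived Shi ketone (30 mol%), KHSO5 (as Oxone, 2KHSO5·KHSO4·K2SO4), K2CO3, Bu4NHSO4, MeCN/CH2(OMe)2–aq. Na2B4O7 buffer, 0 °C
Reagents that add atoms: potassium peroxymonosulfate, [K+].[O-]S(=O)(=O)OO
Why: Shi asymmetric epoxidation: the chiral dioxirane meets the only alkene, an E-trisubstituted one, in a spiro transition state, and since the D-fructose ketone gives R,R epoxides from such alkenes its mirror image should set 1S,10S under reagent control, independent of C8.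

Step 5
Reactants: 8 (2S)-1-chloro-3-[(2S,3S)-3-{2-[(4-methoxybenzyl)oxy]ethyl}-2-methyloxiran-2-yl]propan-2-ol
Product: 10 (2S)-1-[(2S,3S)-3-{2-[(4-methoxybenzyl)oxy]ethyl}-2-methyloxiran-2-yl]but-3-en-2-ol, via terminal epoxide 9 (not isolated)
Conditions: Me3S+ I− (4 equiv), n-BuLi (3.9 equiv), THF, −10 °C; then 8, −10 °C to rt
Reagents that add atoms: trimethylsulfonium iodide, C[S+](C)C.[I-]
Why: The ylide first acts as base and closes the chlorohydrin to the terminal epoxide, then opens it at the CH2 carbon and the betaine loses dimethyl sulfide (sulfonium-ylide one-carbon homologation of an epoxide to an allylic alcohol), while the hindered trisubstituted epoxide and C8 stay untouched.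

Step 6
Reactants: 10 (2S)-1-[(2S,3S)-3-{2-[(4-methoxybenzyl)oxy]ethyl}-2-methyloxiran-2-yl]but-3-en-2-ol; 11 2-(bromomethyl)prop-2-enoic acid
Product: 12 (2S)-1-[(2S,3S)-3-{2-[(4-methoxybenzyl)oxy]ethyl}-2-methyloxiran-2-yl]but-3-en-2-yl 2-(bromomethyl)prop-2-enoate
Conditions: DCC, DMAP (5 mol%), CH2Cl2, 0 °C
Reagents that add atoms: none
Why: Steglich esterification at 0 °C acylates the secondary allylic alcohol under neutral conditions that spare the allylic bromide and the epoxide, with C8 not involved.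

Step 7
Reactants: 12 (2S)-1-[(2S,3S)-3-{2-[(4-methoxybenzyl)oxy]ethyl}-2-methyloxiran-2-yl]but-3-en-2-yl 2-(bromomethyl)prop-2-enoate
Product: 13 (5S)-3-(bromomethyl)-5-{[(2S,3S)-3-{2-[(4-methoxybenzyl)oxy]ethyl}-2-methyloxiran-2-yl]methyl}furan-2(5H)-one
Conditions: second-generation Grubbs catalyst RuCl2(=CHPh)(PCy3)(H2IMes) (5 mol%), CH2Cl2, 40 °C, 5 mM
Reagents that add atoms: none
Why: Ring-closing metathesis of the acrylate and vinyl groups gives the butenolide with loss of ethene, the side chain carrying no competing alkene.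

Step 8
Reactants: 14 but-2-yn-1-ol
Product: 15 (2Z)-3-iodobut-2-en-1-ol
Conditions: NaAlH2(OCH2CH2OMe)2 (Red-Al), THF, 0 °C to rt; then I2, −78 °C
Reagents that add atoms: iodine, II
Why: Alkoxide-directed trans-hydroalumination of the propargylic alcohol places aluminium on C3 and iodinolysis with retention gives the Z iodoalkene that becomes the C4–C5 alkene.

Step 9
Reactants: 15 (2Z)-3-iodobut-2-en-1-ol
Product: 16 (2Z)-3-iodobut-2-enal
Conditions: MnO2 (excess), CH2Cl2, rt, dark
Reagents that add atoms: none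
Why: MnO2 oxidation of the allylic alcohol is neutral and heterogeneous, so the Z β-iodo enal should form without isomerisation.

Step 10
Reactants: 13 (5S)-3-(bromomethyl)-5-{[(2S,3S)-3-{2-[(4-methoxybenzyl)oxy]ethyl}-2-methyloxiran-2-yl]methyl}furan-2(5H)-one; 16 (2Z)-3-iodobut-2-enal
Product: 17 (4S,5S)-4-[(1S,2Z)-1-hydroxy-3-iodobut-2-en-1-yl]-5-{[(2S,3S)-3-{2-[(4-methoxybenzyl)oxy]ethyl}-2-methyloxiran-2-yl]methyl}-3-methylideneoxolan-2-one
Conditions: Zn dust, THF/sat. aq. NH4Cl, 0 °C
Reagents that add atoms: none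
Why: Zinc Barbier allylation: zinc inserts into the allylic bromide only, and the allylzinc adds through its γ-carbon C7 in a closed chair, on the face opposite the C8 substituent (trans lactone, sets C7) and with the aldehyde residue equatorial (sets C6, oxygen syn to C11 along the C5–C8 chain), which regenerates the α-methylene lactone.

Step 11
Reactants: 17 (4S,5S)-4-[(1S,2Z)-1-hydroxy-3-iodobut-2-en-1-yl]-5-{[(2S,3S)-3-{2-[(4-methoxybenzyl)oxy]ethyl}-2-methyloxiran-2-yl]methyl}-3-methylideneoxolan-2-one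
Product: 18 (4R,5S)-4-[(1S,2Z)-1-(tert-butyldimethylsilyloxy)-3-iodobut-2-en-1-yl]-5-{[(2S,3S)-3-{2-[(4-methoxybenzyl)oxy]ethyl}-2-methyloxiran-2-yl]methyl}-3-methylideneoxolan-2-one
Conditions: TBSCl, imidazole, DMAP (cat.), DMF, rt
Reagents that add atoms: tert-butyldimethylsilyl chloride, CC(C)(C)[Si](C)(C)Cl
Why: Silylation of the secondary allylic alcohol with the silyl chloride and imidazole avoids a Lewis-acidic silyl triflate and so spares the epoxide.

Step 12
Reactants: 18 (4R,5S)-4-[(1S,2Z)-1-(tert-butyldimethylsilyloxy)-3-iodobut-2-en-1-yl]-5-{[(2S,3S)-3-{2-[(4-methoxybenzyl)oxy]ethyl}-2-methyloxiran-2-yl]methyl}-3-methylideneoxolan-2-one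
Product: 19 (4R,5S)-4-[(1S,2Z)-1-(tert-butyldimethylsilyloxy)-3-iodobut-2-en-1-yl]-5-{[(2S,3S)-3-(2-hydroxyethyl)-2-methyloxiran-2-yl]methyl}-3-methylideneoxolan-2-one
Conditions: DDQ, CH2Cl2/pH 7 buffer, 0 °C
Reagents that add atoms: none
Why: Oxidative PMB cleavage by DDQ through the stabilised benzylic cation in buffered wet dichloromethane leaves the silyl ether, epoxide, iodoalkene and methylene lactone alone.

Step 13
Reactants: 19 (4R,5S)-4-[(1S,2Z)-1-(tert-butyldimethylsilyloxy)-3-iodobut-2-en-1-yl]-5-{[(2S,3S)-3-(2-hydroxyethyl)-2-methyloxiran-2-yl]methyl}-3-methylideneoxolan-2-one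
Product: 20 2-[(2S,3S)-3-{[(2S,3R)-3-[(1S,2Z)-1-(tert-butyldimethylsilyloxy)-3-iodobut-2-en-1-yl]-4-methylidene-5-oxooxolan-2-yl]methyl}-3-methyloxiran-2-yl]acetaldehyde
Conditions: Dess–Martin periodinane, NaHCO3, CH2Cl2, 0 °C; used at once
Reagents that add atoms: none
Why: Buffered Dess–Martin oxidation stops at the aldehyde and is mild enough for the β,γ-epoxy aldehyde, which is carried on without storage.

Step 14
Reactants: 20 2-[(2S,3S)-3-{[(2S,3R)-3-[(1S,2Z)-1-(tert-butyldimethylsilyloxy)-3-iodobut-2-en-1-yl]-4-methylidene-5-oxooxolan-2-yl]methyl}-3-methyloxiran-2-yl]acetaldehyde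
Product: 21 (1S,4Z,6R,7R,8S,10S)-6-(tert-butyldimethylsilyloxy)-1,10-epoxy-3-hydroxygermacra-4,11(13)-dien-12,8-olide (both C3 epimers)
Conditions: CrCl2 (10 equiv), NiCl2 (1 mol% of the chromium), degassed DMSO, rt, slow addition to 2 mM
Reagents that add atoms: none
Why: Nozaki–Hiyama–Kishi reaction: nickel inserts into the C–I bond with retention of the Z geometry, the alkenylchromium adds only to the aldehyde beside lactone, epoxide and silyl ether, and high dilution favours closure of the ten-membered carbocycle at C3–C4 over oligomers, the C3 configuration being of no consequence.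

Step 15
Reactants: 21 (1S,4Z,6R,7R,8S,10S)-6-(tert-butyldimethylsilyloxy)-1,10-epoxy-3-hydroxygermacra-4,11(13)-dien-12,8-olide
Product: 22 (1S,4Z,6R,7R,8S,10S)-6-(tert-butyldimethylsilyloxy)-1,10-epoxy-3-oxogermacra-4,11(13)-dien-12,8-olide
Conditions: Dess–Martin periodinane, NaHCO3, CH2Cl2, 0 °C
Reagents that add atoms: none
Why: Buffered Dess–Martin oxidation converts both allylic C3 epimers into the one enone, and the neutral medium avoids β-elimination of the β,γ-epoxy ketone.

Step 16
Reactants: 22 (1S,4Z,6R,7R,8S,10S)-6-(tert-butyldimethylsilyloxy)-1,10-epoxy-3-oxogermacra-4,11(13)-dien-12,8-olide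
Product: 23 (1S,4Z,6R,7R,8S,10R)-6-(tert-butyldimethylsilyloxy)-3,10-epoxy-1-hydroxygermacra-2,4,11(13)-trien-12,8-olide
Conditions: Sc(OTf)3 (10 mol%), 4 Å molecular sieves, CH2Cl2, −40 to −10 °C; Et3N quench
Reagents that add atoms: none
Why: Proposed new method: Sc(OTf)3 binds the epoxide oxygen, the C10–O bond lengthens at the tertiary carbon, and the C3 carbonyl oxygen, lying transannular on the inner face of the ten-membered ring, bonds to C10 opposite the departing oxygen; the 2-alkenyl oxocarbenium ion then gives up a C2 proton, which ends on the C1 alkoxide, so the whole is a catalytic isomerisation. The closest known reaction type is the acid-catalysed cycloisomerisation of β,γ-epoxy ketones to 3-hydroxy-2,3-dihydrofurans (first stage of the epoxy-ketone furan synthesis), together with acid-catalysed transannular openings of germacranolide 1,10-epoxides; here the quaternary C10 blocks aromatisation and the new ring is a bridge. The five-membered oxygen ring O–C3–C2–C1–C10 closes in the 5-endo mode on the epoxide, the 4-exo alternative at C1 leading only to an oxetane. C10 is the one stereocentre made and it forms with inversion, so it is fixed by the 10S epoxide of step 4 and by the inside trajectory of the oxygen, while C1 keeps its configuration. The step needs oxygen rather than carbon cyclisation and attack at C10 rather than C1: the C4–C5 alkene is conjugated to the ketone and too electron-poor to act as the π-nucleophile that leads to eudesmanes, the same conjugation makes the carbonyl oxygen more basic, and the tertiary C10 carries the developing charge.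

Step 17
Reactants: 23 (1S,4Z,6R,7R,8S,10R)-6-(tert-butyldimethylsilyloxy)-3,10-epoxy-1-hydroxygermacra-2,4,11(13)-trien-12,8-olide
Product: 24 (4Z,6R,7R,8S,10R)-6-(tert-butyldimethylsilyloxy)-3,10-epoxy-1-oxogermacra-2,4,11(13)-trien-12,8-olide
Conditions: Dess–Martin periodinane, NaHCO3, CH2Cl2, 0 °C
Reagents that add atoms: none
Why: Dess–Martin oxidation of the allylic C1 alcohol gives the 3(2H)-furanone, a vinylogous ester far more robust than the dienyl ether, with no stereocentre affected.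

Step 18
Reactants: 24 (4Z,6R,7R,8S,10R)-6-(tert-butyldimethylsilyloxy)-3,10-epoxy-1-oxogermacra-2,4,11(13)-trien-12,8-olide
Product: 25 (4Z,6R,7S,8S,10R)-3,10-epoxy-6-hydroxy-1-oxogermacra-2,4,11(13)-trien-12,8-olide
Conditions: HF·pyridine, pyridine, THF, 0 °C to rt
Reagents that add atoms: none
Why: Fluoride-mediated desilylation with buffered HF·pyridine frees the C6 alcohol without the base that the Michael acceptors would not tolerate.

Step 19
Reactants: 26 ethyl (3R)-3-hydroxybutanoate
Product: 27 ethyl (2R,3R)-2-[(dimethylamino)methyl]-3-hydroxybutanoate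
Conditions: LiN(i-Pr)2 (2.2 equiv), THF, −78 to −20 °C; CH2=NMe2+ I−, −78 °C to rt
Reagents that add atoms: N,N-dimethylmethyleneiminium iodide, C=[N+](C)C.[I-]
Why: Fráter–Seebach alkylation: the alkoxide-enolate dianion of the β-hydroxy ester is aminomethylated by the iminium salt (Mannich reaction) anti to the C3 oxygen, and C3 itself is not touched.

Step 20
Reactants: 27 ethyl (2R,3R)-2-[(dimethylamino)methyl]-3-hydroxybutanoate
Product: 29 ethyl (3R)-3-hydroxy-2-methylidenebutanoate, via ammonium iodide 28 (not isolated)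
Conditions: MeI, MeOH, rt; then DBU, CH2Cl2, rt
Reagents that add atoms: none
Why: Exhaustive methylation turns the amine into a leaving group and base-induced β-elimination (E1cB, Hofmann type) gives the α-methylene ester, removing the C2 centre and leaving C3 as R.

Step 21
Reactants: 29 ethyl (3R)-3-hydroxy-2-methylidenebutanoate
Product: 30 ethyl (3R)-3-(tert-butyldimethylsilyloxy)-2-methylidenebutanoate
Conditions: TBSCl, imidazole, DMF, rt
Reagents that add atoms: tert-butyldimethylsilyl chloride, CC(C)(C)[Si](C)(C)Cl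
Why: Standard silylation masks the secondary hydroxyl so that the acid cannot acylate itself in step 23.

Step 22
Reactants: 30 ethyl (3R)-3-(tert-butyldimethylsilyloxy)-2-methylidenebutanoate
Product: 31 (3R)-3-(tert-butyldimethylsilyloxy)-2-methylidenebutanoic acid
Conditions: LiOH, THF/MeOH/H2O, rt; then 1 M HCl to pH 3
Reagents that add atoms: lithium hydroxide, [Li+].[OH-]
Why: Saponification of the ethyl ester proceeds at room temperature, the hindered β-silyloxy acrylate resisting conjugate addition of hydroxide.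

Step 23
Reactants: 25 (4Z,6R,7S,8S,10R)-3,10-epoxy-6-hydroxy-1-oxogermacra-2,4,11(13)-trien-12,8-olide; 31 (3R)-3-(tert-butyldimethylsilyloxy)-2-methylidenebutanoic acid
Product: 33 (4Z,6R,7R,8S,10R)-6-{[(3R)-3-(tert-butyldimethylsilyloxy)-2-methylidenebutanoyl]oxy}-3,10-epoxy-1-oxogermacra-2,4,11(13)-trien-12,8-olide, via mixed anhydride 32 (not isolated)
Conditions: 2,4,6-trichlorobenzoyl chloride, Et3N, toluene, rt; then 25, DMAP, rt
Reagents that add atoms: none
Why: Yamaguchi esterification through the mixed anhydride and the acylpyridinium ion acylates the hindered secondary C6 alcohol with retention at C6 and at the side-chain carbinol.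

Step 24
Reactants: 33 (4Z,6R,7R,8S,10R)-6-{[(3R)-3-(tert-butyldimethylsilyloxy)-2-methylidenebutanoyl]oxy}-3,10-epoxy-1-oxogermacra-2,4,11(13)-trien-12,8-olide
Product: 34 (4Z,6R,7R,8S,10R)-3,10-epoxy-6-{[(3R)-3-hydroxy-2-methylidenebutanoyl]oxy}-1-oxogermacra-2,4,11(13)-trien-12,8-olide (CNP0266753.1)
Conditions: HF·pyridine, THF, 0 °C to rt
Reagents that add atoms: none
Why: Fluoride desilylation of the last secondary silyl ether under non-basic conditions should release the target without disturbing the furanone or the two acrylate units.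

**Compound list**
1 | pent-3-yn-1-ol | CC#CCCO | starting material
2 | 1-methoxy-4-[(pent-3-yn-1-yloxy)methyl]benzene | CC#CCCOCc1ccc(OC)cc1 | intermediate
3 | 1-{[(3E)-4-iodopent-3-en-1-yl]oxymethyl}-4-methoxybenzene | C/C(I)=C\CCOCc1ccc(OC)cc1 | intermediate
4 | (S)-epichlorohydrin, (2S)-2-(chloromethyl)oxirane | ClC[C@@H]1CO1 | starting material
5 | (2Z)-5-[(4-methoxybenzyl)oxy]pent-2-en-2-yllithium | C/C([Li])=C\CCOCc1ccc(OC)cc1 | intermediate
6 | (2E)-5-[(4-methoxybenzyl)oxy]pent-2-en-2-ylmagnesium bromide | C/C([Mg]Br)=C\CCOCc1ccc(OC)cc1 | intermediate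
7 | (2S,4E)-1-chloro-7-[(4-methoxybenzyl)oxy]-4-methylhept-4-en-2-ol | ClC[C@@H](O)C/C(C)=C/CCOCc1ccc(OC)cc1 | intermediate
8 | (2S)-1-chloro-3-[(2S,3S)-3-{2-[(4-methoxybenzyl)oxy]ethyl}-2-methyloxiran-2-yl]propan-2-ol | ClC[C@@H](O)C[C@]1(C)O[C@H]1CCOCc2ccc(OC)cc2 | intermediate
9 | (2S,3S)-3-{2-[(4-methoxybenzyl)oxy]ethyl}-2-methyl-2-{[(2S)-oxiran-2-yl]methyl}oxirane | C1O[C@H]1C[C@]2(C)O[C@H]2CCOCc3ccc(OC)cc3 | intermediate
10 | (2S)-1-[(2S,3S)-3-{2-[(4-methoxybenzyl)oxy]ethyl}-2-methyloxiran-2-yl]but-3-en-2-ol | C=C[C@@H](O)C[C@]1(C)O[C@H]1CCOCc2ccc(OC)cc2 | intermediate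
11 | 2-(bromomethyl)prop-2-enoic acid | C=C(CBr)C(=O)O | starting material
12 | (2S)-1-[(2S,3S)-3-{2-[(4-methoxybenzyl)oxy]ethyl}-2-methyloxiran-2-yl]but-3-en-2-yl 2-(bromomethyl)prop-2-enoate | C=C(CBr)C(=O)O[C@H](C=C)C[C@]1(C)O[C@H]1CCOCc2ccc(OC)cc2 | intermediate
13 | (5S)-3-(bromomethyl)-5-{[(2S,3S)-3-{2-[(4-methoxybenzyl)oxy]ethyl}-2-methyloxiran-2-yl]methyl}furan-2(5H)-one | O=C1O[C@@H](C[C@]2(C)O[C@H]2CCOCc3ccc(OC)cc3)C=C1CBr | intermediate
14 | but-2-yn-1-ol | CC#CCO | starting material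
15 | (2Z)-3-iodobut-2-en-1-ol | C/C(I)=C/CO | intermediate
16 | (2Z)-3-iodobut-2-enal | C/C(I)=C/C=O | intermediate
17 | (4S,5S)-4-[(1S,2Z)-1-hydroxy-3-iodobut-2-en-1-yl]-5-{[(2S,3S)-3-{2-[(4-methoxybenzyl)oxy]ethyl}-2-methyloxiran-2-yl]methyl}-3-methylideneoxolan-2-one | C=C1C(=O)O[C@@H](C[C@]2(C)O[C@H]2CCOCc3ccc(OC)cc3)[C@@H]1[C@H](O)/C=C(\I)C | intermediate
18 | (4R,5S)-4-[(1S,2Z)-1-(tert-butyldimethylsilyloxy)-3-iodobut-2-en-1-yl]-5-{[(2S,3S)-3-{2-[(4-methoxybenzyl)oxy]ethyl}-2-methyloxiran-2-yl]methyl}-3-methylideneoxolan-2-one | C=C1C(=O)O[C@@H](C[C@]2(C)O[C@H]2CCOCc3ccc(OC)cc3)[C@@H]1[C@H](O[Si](C)(C)C(C)(C)C)/C=C(\I)C | intermediate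
19 | (4R,5S)-4-[(1S,2Z)-1-(tert-butyldimethylsilyloxy)-3-iodobut-2-en-1-yl]-5-{[(2S,3S)-3-(2-hydroxyethyl)-2-methyloxiran-2-yl]methyl}-3-methylideneoxolan-2-one | C=C1C(=O)O[C@@H](C[C@]2(C)O[C@H]2CCO)[C@@H]1[C@H](O[Si](C)(C)C(C)(C)C)/C=C(\I)C | intermediate
20 | 2-[(2S,3S)-3-{[(2S,3R)-3-[(1S,2Z)-1-(tert-butyldimethylsilyloxy)-3-iodobut-2-en-1-yl]-4-methylidene-5-oxooxolan-2-yl]methyl}-3-methyloxiran-2-yl]acetaldehyde | C=C1C(=O)O[C@@H](C[C@]2(C)O[C@H]2CC=O)[C@@H]1[C@H](O[Si](C)(C)C(C)(C)C)/C=C(\I)C | intermediate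
21 | (1S,4Z,6R,7R,8S,10S)-6-(tert-butyldimethylsilyloxy)-1,10-epoxy-3-hydroxygermacra-4,11(13)-dien-12,8-olide, C3 epimers | C=C1C(=O)O[C@H]2C[C@]3(C)O[C@H]3CC(O)/C(C)=C\[C@@H](O[Si](C)(C)C(C)(C)C)[C@H]12 | intermediate
22 | (1S,4Z,6R,7R,8S,10S)-6-(tert-butyldimethylsilyloxy)-1,10-epoxy-3-oxogermacra-4,11(13)-dien-12,8-olide | C=C1C(=O)O[C@H]2C[C@]3(C)O[C@H]3CC(=O)/C(C)=C\[C@@H](O[Si](C)(C)C(C)(C)C)[C@H]12 | intermediate
23 | (1S,4Z,6R,7R,8S,10R)-6-(tert-butyldimethylsilyloxy)-3,10-epoxy-1-hydroxygermacra-2,4,11(13)-trien-12,8-olide | C=C1C(=O)O[C@H]2C[C@@]3(C)OC(=C[C@@H]3O)/C(C)=C\[C@@H](O[Si](C)(C)C(C)(C)C)[C@H]12 | intermediate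
24 | (4Z,6R,7R,8S,10R)-6-(tert-butyldimethylsilyloxy)-3,10-epoxy-1-oxogermacra-2,4,11(13)-trien-12,8-olide | C=C1C(=O)O[C@H]2C[C@@]3(C)OC(=CC3=O)/C(C)=C\[C@@H](O[Si](C)(C)C(C)(C)C)[C@H]12 | intermediate
25 | (4Z,6R,7S,8S,10R)-3,10-epoxy-6-hydroxy-1-oxogermacra-2,4,11(13)-trien-12,8-olide | C=C1C(=O)O[C@H]2C[C@@]3(C)OC(=CC3=O)/C(C)=C\[C@@H](O)[C@H]12 | intermediate
26 | ethyl (3R)-3-hydroxybutanoate | CCOC(=O)C[C@@H](C)O | starting material
27 | ethyl (2R,3R)-2-[(dimethylamino)methyl]-3-hydroxybutanoate | CCOC(=O)[C@H](CN(C)C)[C@@H](C)O | intermediate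
28 | [(2R,3R)-2-(ethoxycarbonyl)-3-hydroxybutyl]trimethylammonium iodide | CCOC(=O)[C@H](C[N+](C)(C)C)[C@@H](C)O.[I-] | intermediate
29 | ethyl (3R)-3-hydroxy-2-methylidenebutanoate | CCOC(=O)C(=C)[C@@H](C)O | intermediate
30 | ethyl (3R)-3-(tert-butyldimethylsilyloxy)-2-methylidenebutanoate | CCOC(=O)C(=C)[C@@H](C)O[Si](C)(C)C(C)(C)C | intermediate
31 | (3R)-3-(tert-butyldimethylsilyloxy)-2-methylidenebutanoic acid | OC(=O)C(=C)[C@@H](C)O[Si](C)(C)C(C)(C)C | intermediate
32 | (3R)-3-(tert-butyldimethylsilyloxy)-2-methylidenebutanoic 2,4,6-trichlorobenzoic anhydride | C=C(C(=O)OC(=O)c1c(Cl)cc(Cl)cc1Cl)[C@@H](C)O[Si](C)(C)C(C)(C)C | intermediate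
33 | (4Z,6R,7R,8S,10R)-6-{[(3R)-3-(tert-butyldimethylsilyloxy)-2-methylidenebutanoyl]oxy}-3,10-epoxy-1-oxogermacra-2,4,11(13)-trien-12,8-olide | C=C1C(=O)O[C@H]2C[C@@]3(C)OC(=CC3=O)/C(C)=C\[C@@H](OC(=O)C(=C)[C@@H](C)O[Si](C)(C)C(C)(C)C)[C@H]12 | intermediate
34 | (4Z,6R,7R,8S,10R)-3,10-epoxy-6-{[(3R)-3-hydroxy-2-methylidenebutanoyl]oxy}-1-oxogermacra-2,4,11(13)-trien-12,8-olide (CNP0266753.1) | C=C1C(=O)O[C@H]2C[C@@]3(C)OC(=CC3=O)/C(C)=C\[C@@H](OC(=O)C(=C)[C@@H](C)O)[C@H]12 | target

**Step count**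
Total: 24 steps. Longest linear sequence: 18 steps (steps 1–7, 10–18, 23, 24, from pent-3-yn-1-ol).

**Steps most likely to fail**

Step 16 (key step). The activated epoxide may collapse by hydride shift or proton loss at C10 (Meinwald rearrangement, allylic alcohol) or by enolisation toward C2 and β-elimination before the carbonyl oxygen closes the ring, and the acid-labile dienyl ether may ionise at C1. The fallback uses known chemistry, sets out from 21 and returns at 24, letting the C3 alcohol instead of the ketone open the epoxide. The C3 epimer of 21 whose hydroxyl points into the ring is treated with catalytic camphorsulfonic acid in CH2Cl2 at 0 °C; acid-catalysed 5-endo opening of the 3,4-epoxy alcohol at the tertiary carbon, with inversion at C10, gives the bridged tetrahydrofuranol F1. Dess–Martin oxidation of the C1 alcohol gives the bridged tetrahydrofuran-3-one F2. Soft enolisation with TMSOTf and Et3N can only go toward C2, because C10 is quaternary, and gives the trimethylsilyl enol ether F3. Saegusa–Ito oxidation with Pd(OAc)2 in MeCN then introduces the C2–C3 double bond and delivers furanone 24. The C3 epimer that cannot cyclise is recycled by oxidation to 22 and reduction back to 21.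

Step 14. Oligomerisation may outrun closure of the ten-membered ring, the β,γ-epoxy aldehyde may undergo β-elimination, and trivalent chromium salts or the new chromium alkoxide may open the epoxide. The fallback sets out from 19 and returns at 22, replacing the aldehyde addition by an intramolecular acylation. Iodine is exchanged for tin with Me3SnSnMe3 and Pd(PPh3)4 to give the alkenylstannane alcohol F4. Dess–Martin oxidation gives the stannyl aldehyde F5, which is taken on directly by Pinnick oxidation (NaClO2, NaH2PO4, 2-methylbut-2-ene) to the stannyl acid F6. Neutral activation with 1-chloro-N,N,2-trimethylprop-1-en-1-amine gives the acid chloride F7, which is not isolated. Intramolecular Stille acylation (Pd2(dba)3, tri(2-furyl)phosphine, high dilution) then closes the ring and gives ketone 22 directly, so that neither an aldehyde nor chromium salts meet the epoxide and step 15 falls away.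

Step 10. Facial control at the aldehyde carbon may erode if boat and chair arrangements compete, and zinc halide may isomerise the Z iodoenal to its E isomer before it reacts. The fallback sets out from 13 and returns at 18, building the iodoalkene after the allylation. Butenolide 13 is allylated under the same zinc conditions with the robust (tert-butyldimethylsilyloxy)acetaldehyde to give the C6 alcohol with a silylated C5 hydroxyl F8. Silylation of the C6 hydroxyl (TBSCl, imidazole) gives the bis-silyl ether F9. Selective cleavage of the primary silyl ether (HF·pyridine, pyridine, THF, 0 °C) gives the primary alcohol F10, and Dess–Martin oxidation gives the α-silyloxy aldehyde F11. Stork–Zhao olefination with the ylide from (1-iodoethyl)triphenylphosphonium iodide and NaN(SiMe3)2 at −78 °C installs the Z iodoalkene and meets the route at 18.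

**Further compounds**
F1 | step 16 | (1S,3R,4Z,6R,7R,8S,10R)-6-(tert-butyldimethylsilyloxy)-3,10-epoxy-1-hydroxygermacra-4,11(13)-dien-12,8-olide | C=C1C(=O)O[C@H]2C[C@@]3(C)O[C@H](C[C@@H]3O)/C(C)=C\[C@@H](O[Si](C)(C)C(C)(C)C)[C@H]12
F2 | step 16 | (3R,4Z,6R,7R,8S,10R)-6-(tert-butyldimethylsilyloxy)-3,10-epoxy-1-oxogermacra-4,11(13)-dien-12,8-olide | C=C1C(=O)O[C@H]2C[C@@]3(C)O[C@H](CC3=O)/C(C)=C\[C@@H](O[Si](C)(C)C(C)(C)C)[C@H]12
F3 | step 16 | (3R,4Z,6R,7R,8S,10R)-6-(tert-butyldimethylsilyloxy)-3,10-epoxy-1-(trimethylsilyloxy)germacra-1,4,11(13)-trien-12,8-olide | C=C1C(=O)O[C@H]2C[C@@]3(C)O[C@H](C=C3O[Si](C)(C)C)/C(C)=C\[C@@H](O[Si](C)(C)C(C)(C)C)[C@H]12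
F4 | step 14 | trimethylstannyl analogue of 19 (SnMe3 in place of iodine, Z) | C=C1C(=O)O[C@@H](C[C@]2(C)O[C@H]2CCO)[C@@H]1[C@H](O[Si](C)(C)C(C)(C)C)/C=C(\[Sn](C)(C)C)C
F5 | step 14 | trimethylstannyl analogue of aldehyde 20 | C=C1C(=O)O[C@@H](C[C@]2(C)O[C@H]2CC=O)[C@@H]1[C@H](O[Si](C)(C)C(C)(C)C)/C=C(\[Sn](C)(C)C)C
F6 | step 14 | C3 carboxylic acid of the stannane series | C=C1C(=O)O[C@@H](C[C@]2(C)O[C@H]2CC(=O)O)[C@@H]1[C@H](O[Si](C)(C)C(C)(C)C)/C=C(\[Sn](C)(C)C)C
F7 | step 14 | C3 acid chloride of the stannane series | C=C1C(=O)O[C@@H](C[C@]2(C)O[C@H]2CC(=O)Cl)[C@@H]1[C@H](O[Si](C)(C)C(C)(C)C)/C=C(\[Sn](C)(C)C)C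
F8 | step 10 | (4S,5S)-4-[(1S)-2-(tert-butyldimethylsilyloxy)-1-hydroxyethyl]-5-{[(2S,3S)-3-{2-[(4-methoxybenzyl)oxy]ethyl}-2-methyloxiran-2-yl]methyl}-3-methylideneoxolan-2-one | C=C1C(=O)O[C@@H](C[C@]2(C)O[C@H]2CCOCc3ccc(OC)cc3)[C@@H]1[C@H](O)CO[Si](C)(C)C(C)(C)C
F9 | step 10 | bis(tert-butyldimethylsilyl) ether of F8 | C=C1C(=O)O[C@@H](C[C@]2(C)O[C@H]2CCOCc3ccc(OC)cc3)[C@@H]1[C@H](O[Si](C)(C)C(C)(C)C)CO[Si](C)(C)C(C)(C)C
F10 | step 10 | primary alcohol from F9 (C6 silyl ether kept) | C=C1C(=O)O[C@@H](C[C@]2(C)O[C@H]2CCOCc3ccc(OC)cc3)[C@@H]1[C@H](O[Si](C)(C)C(C)(C)C)CO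
F11 | step 10 | α-silyloxy aldehyde from F10 | C=C1C(=O)O[C@@H](C[C@]2(C)O[C@H]2CCOCc3ccc(OC)cc3)[C@@H]1[C@H](O[Si](C)(C)C(C)(C)C)C=O
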